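The data stem from a simulated flask from invented constants, noise included.

4 questions stood before me: which flask ends highest in side product, and how much side product each of noon, dusk and winter holds. My decision for the next run was whether the electrophile may be fed or must be in the flask from the start.

| flask | acidic substrate | free base | electrophile | remark | time |
|---|---|---|---|---|---|
| theta | 0.18 M | 0.45 M | 0.27 M | run made earlier |  |
| epsilon | 0.25 M | 0.45 M | 0.27 M | run made earlier |  |
| zeta | 0.40 M | 0.45 M | 0.27 M | run made earlier |  |
| noon | 0.18 M (fed, over 5.0 h) | 0.450 M | 0.270 M | all else is in the flask from the start; the feed brings no volume worth counting | 8.0 h |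
| dusk | 0.18 M | 0.450 M | 0.270 M | everything together at the start | 8.0 h |
| winter | 0.18 M | 0.450 M | 0.270 M (fed, over 5.0 h) | all else is in the flask from the start; the feed brings no volume worth counting | 8.0 h |

| run | time / h | side product / % | target / % |
|---|---|---|---|
| theta | 1.33 | 18.7 | 6.7 |
| theta | 2.50 | 33.6 | 13.7 |
| theta | 4.00 | 45.6 | 17.7 |
| theta | 5.00 | 50.8 | 18.6 |
| epsilon | 2.50 | 29.6 | 11.9 |
| epsilon | 5.00 | 47.0 | 16.2 |
| epsilon | 8.00 | 58.7 | 18.3 |
| epsilon | 10.0 | 63.7 | 20.6 |
| zeta | 1.33 | 16.0 | 4.7 |
| zeta | 3.00 | 29.8 | 9.2 |
| zeta | 6.00 | 44.3 | 15.1 |
| zeta | 10.0 | 54.7 | 18.0 |

(standard deviation of a reading: 1 percentage point)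

- amounts and yields of target count crystals too
- given per volume of solution although it is solid: crystals
- steps under discussion: crystals <-> target; acidic substrate + free base <-> protonated base + anion; anion -> side product; electrophile + anion -> target

1. the flask that comes out highest in amount of side product, in percent of the acidic substrate charged, or "all alike" when all lie within 1.5 percentage points (noon / dusk / winter / all alike)
2. side product at the end, in percent of the acidic substrate charged, noon
3. side product at the end, in percent of the acidic substrate charged, dusk
4. side product at the end, in percent of the acidic substrate charged, winter

The anion has two exits. The side step takes anion by itself, while the capture step also needs electrophile, so it counts as pseudo-first-order in anion, in proportion to the electrophile standing. I carried one quantity, the side ratio, meaning side product formed per target formed with electrophile near its charge. I read it from theta, which by 5.00 h had used 12.4% of its electrophile: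

rho = 50.8% / 18.6% = 2.73

My rule was that the ratio equals rho divided by e, where e is the fraction of electrophile charge present while side product forms. Scaling epsilon's turnover at 8.00 h by the theta/epsilon turnover at 5.00 h gave dusk's turnover, and so its side product:

turnover = 84.6%; dusk = 61.9%

In noon the acidic substrate has on average 5.50 h in the flask, and extending theta's last slope to that age gave 53.4%.

In winter, e climbs during the feed. I weighted e by theta's side product, taking e as 0.250 up to 2.50 h, 0.750 from there to 5.00 h, and near its charge afterwards, and I assumed dusk's turnover:

mean e = 0.523; ratio = 5.22; winter = 71.0%

In my reckoning, winter stood 9.1 percentage points higher in side product than dusk, so I would charge the electrophile at the start.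

The forecast named winter, with 52%, 61% and 69% for noon, dusk and winter, reasoning that “little electrophile is present early”. The flasks gave 53.3%, 62.2% and 69.2%, winter highest.

    crystals ⇌ target, rate k1*(cs1 - [target]) while solid is left; crystals form when [target] > cs1 (solubility = 2.80 mM, k = 4.80 h⁻¹)
    acidic substrate + free base ⇌ protonated base + anion, settled at all times (K = 1.20)
    anion → side product (k = 0.250 h⁻¹)
    electrophile + anion → target (k = 0.360 L mol⁻¹ h⁻¹)

In winter at 2.38 h, anion went to side product 5.6 times as fast as to target, about twice rho, and winter ended with 5.25 side product per target, against my 5.22 and dusk's 2.79. A winter flask with free base lowered to 0.11 M still held 46.1% as acidic substrate at the end, and with the same electrophile feed its 38.7% of side product stood at 5.00 per target.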